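**Plan**

- The retrosynthesis first opens the 2,2-dimethyl-2H-pyran ring (O1, C2, C3, C4, C4a, C8a) at O1–C2 and C4–C4a. This ring is fused to an arene whose C4a is the only uncrowded carbon ortho to the oxygen-bearing C8a and lies para to the C7 methoxy group, so a free phenol and 3-methyl-2-butenal can build it in one operation.
- The second cut is the aryl–C bond at the benzylic, allylic stereocentre of the side chain, giving a benzofuranyl pentadiene and an arylboronic acid.
- The diene goes back to an enal (terminal C=CH2 by methylenation). The furan ring (C3–C3a and O1–C2 of the benzofuran) goes back to 5-iodo-2,4-dihydroxyacetophenone and (E)-3-methylpent-2-en-4-yn-1-ol.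
- Forward order: benzofuran ring (step 2), diene (steps 3–5), union with the aryl unit (step 8), pyran ring last (step 10).
- The E alkene is carried through from the commercial E-enynol. The single S centre is set by the chiral ligand on nickel in step 8. Step 10 creates no stereocentre.

Key step: step 10

Assumption: the sense of induction of the nickel/spiro-aminophosphine catalyst is taken to follow that of simple 1-aryl-1,3-dienes, and the ligand antipode is chosen so that step 8 gives the 4S product.

**Route**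

Step 1
Reactants: 1 2,4-dihydroxyacetophenone
Product: 2 1-(2,4-dihydroxy-5-iodophenyl)ethanone
Conditions: ICl, AcOH, rt
Reagents that add atoms: iodine monochloride, ClI
Why: Electrophilic aromatic iodination should go to C5, which is para to the chelated 2-hydroxyl and ortho to the 4-hydroxyl and is less crowded than C3 between the two hydroxyls.

Step 2
Reactants: 2 1-(2,4-dihydroxy-5-iodophenyl)ethanone; 3 (E)-3-methylpent-2-en-4-yn-1-ol
Product: 5 1-[6-hydroxy-2-[(2E)-4-hydroxybut-2-en-2-yl]-1-benzofuran-5-yl]ethanone, via alkynylphenol 4 (not isolated)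
Conditions: PdCl2(PPh3)2 (cat.), CuI (cat.), Et3N, DMF, 60 °C, degassed
Reagents that add atoms: none
Why: Sonogashira coupling at the C–I bond should give ortho-alkynylphenol 4, which under the same palladium/copper/amine conditions undergoes 5-endo-dig cycloisomerisation (Castro–Stephens/Larock-type benzofuran annulation) onto the only hydroxyl ortho to the alkyne, leaving the E alkene of 3 untouched.

Step 3
Reactants: 5 1-[6-hydroxy-2-[(2E)-4-hydroxybut-2-en-2-yl]-1-benzofuran-5-yl]ethanone
Product: 6 (2E)-3-(5-acetyl-6-hydroxy-1-benzofuran-2-yl)but-2-enal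
Conditions: activated MnO2, CH2Cl2, rt
Reagents that add atoms: none
Why: Allylic oxidation with MnO2 is selective for the allylic alcohol under neutral heterogeneous conditions, so the chelated phenol, the ketone and the alkene geometry should be preserved.

Step 4
Reactants: 6 (2E)-3-(5-acetyl-6-hydroxy-1-benzofuran-2-yl)but-2-enal
Product: 7 (2E)-3-[5-acetyl-6-(tert-butyldimethylsilyloxy)-1-benzofuran-2-yl]but-2-enal
Conditions: TBSCl, imidazole, DMAP (cat.), DMF, rt
Reagents that add atoms: tert-butyldimethylsilyl chloride, CC(C)(C)[Si](C)(C)Cl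
Why: Corey silylation of the phenol removes the only acidic proton before the ylide and nickel steps, with DMAP helping to overcome the hydrogen bond to the acetyl group.

Step 5
Reactants: 7 (2E)-3-[5-acetyl-6-(tert-butyldimethylsilyloxy)-1-benzofuran-2-yl]but-2-enal
Product: 8 1-[6-(tert-butyldimethylsilyloxy)-2-[(2E)-penta-2,4-dien-2-yl]-1-benzofuran-5-yl]ethanone
Conditions: Ph3PCH3Br (1.15 equiv), KN(SiMe3)2 (1.1 equiv), THF, 0 °C; then 7, −78 → 0 °C
Reagents that add atoms: methyltriphenylphosphonium bromide, C[P+](c1ccccc1)(c1ccccc1)c1ccccc1.[Br-]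
Why: Wittig methylenation with a slight deficit of base should take the aldehyde much faster than the aryl methyl ketone at low temperature and cannot alter the existing trisubstituted E alkene.

Step 6
Reactants: 9 4-bromo-3-methoxyphenol
Product: 10 (4-bromo-3-methoxyphenoxy)(tert-butyl)dimethylsilane
Conditions: TBSCl, imidazole, CH2Cl2, rt
Reagents that add atoms: tert-butyldimethylsilyl chloride, CC(C)(C)[Si](C)(C)Cl
Why: Corey silylation protects the phenol so that the following halogen–lithium exchange is not quenched.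

Step 7
Reactants: 10 (4-bromo-3-methoxyphenoxy)(tert-butyl)dimethylsilane
Product: 13 [4-(tert-butyldimethylsilyloxy)-2-methoxyphenyl]boronic acid, via aryllithium 11 (not isolated), via lithium aryltriisopropoxyborate 12 (not isolated)
Conditions: n-BuLi, THF, −78 °C; B(OiPr)3, −78 °C → rt; 1 M aq. HCl to pH 5–6, 0 °C
Reagents that add atoms: triisopropyl borate, CC(C)OB(OC(C)C)OC(C)C; water, O
Why: Bromine–lithium exchange, borate trapping and mild hydrolysis is the standard arylboronic acid synthesis, and the carbanion is para to the silyloxy group, so no silyl migration to carbon can occur.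

Step 8
Reactants: 8 1-[6-(tert-butyldimethylsilyloxy)-2-[(2E)-penta-2,4-dien-2-yl]-1-benzofuran-5-yl]ethanone; 13 [4-(tert-butyldimethylsilyloxy)-2-methoxyphenyl]boronic acid (2 equiv)
Product: 14 1-[6-(tert-butyldimethylsilyloxy)-2-[(2E,4S)-4-[4-(tert-butyldimethylsilyloxy)-2-methoxyphenyl]pent-2-en-2-yl]-1-benzofuran-5-yl]ethanone
Conditions: Ni(cod)2 (10 mol %), chiral 7-amino-7'-[bis(3,5-di-tert-butylphenyl)phosphino]-1,1'-spirobiindane (12 mol %, antipode per the assumption), MeOH/THF, 30 °C
Reagents that add atoms: none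
Why: This is the nickel-hydride-type enantioselective 1,2-hydroarylation of an aryl-substituted 1,3-diene with an arylboronic acid in methanol, in which hydrogen goes to the terminal CH2, the η3-allylnickel is arylated at its methyl-bearing terminus rather than at the fully substituted one so that the E alkene stays conjugated with the benzofuran, and the chiral aminophosphine on zerovalent nickel selects the allyl face and so sets the 4S centre.

Step 9
Reactants: 14 1-[6-(tert-butyldimethylsilyloxy)-2-[(2E,4S)-4-[4-(tert-butyldimethylsilyloxy)-2-methoxyphenyl]pent-2-en-2-yl]-1-benzofuran-5-yl]ethanone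
Product: 15 1-[6-hydroxy-2-[(2E,4S)-4-(4-hydroxy-2-methoxyphenyl)pent-2-en-2-yl]-1-benzofuran-5-yl]ethanone
Conditions: Bu4NF (2.5 equiv), AcOH (2.5 equiv), THF, 0 °C → rt
Reagents that add atoms: none
Why: Fluoride-mediated desilylation cleaves both aryl silyl ethers, and the acetic acid buffer keeps the medium too weakly basic to touch the benzylic, allylic centre or the alkene.

Step 10
Reactants: 15 1-[6-hydroxy-2-[(2E,4S)-4-(4-hydroxy-2-methoxyphenyl)pent-2-en-2-yl]-1-benzofuran-5-yl]ethanone; 16 3-methyl-2-butenal (2 equiv)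
Product: 18 1-[6-hydroxy-2-[(2E,4S)-4-(7-methoxy-2,2-dimethyl-2H-chromen-6-yl)pent-2-en-2-yl]-1-benzofuran-5-yl]ethanone, via ortho-quinone methide 17 (not isolated)
Conditions: ethylenediammonium diacetate (20 mol %), xylene, 110–130 °C
Reagents that add atoms: none
Why: The ammonium acetate turns 16 into an iminium electrophile that the non-chelated phenol of 15 attacks through its ring carbon ortho to OH and para to OMe (Knoevenagel-type condensation, forming C4–C4a), and loss of amine and water gives ortho-quinone methide 17, a 1-oxatriene. 17 should close by thermal disrotatory oxa-6π electrocyclisation, which forms O1–C2, completes the six-membered 2H-pyran ring and restores the arene. The closest known reaction type is the amine- or ethylenediammonium diacetate-mediated chromenylation of phenols with α,β-unsaturated aldehydes (formal [3+3] annulation). No stereocentre is created, and the nearly neutral medium should leave the S centre, the E alkene and the new acid-sensitive chromene alone. The step needs site selectivity between the two carbons ortho to the reacting hydroxyl, which is secured because one is wedged between OH and OMe while the other has an unsubstituted CH as neighbour; it also needs selectivity between the two phenols, which is secured because the benzofuran hydroxyl is tied up in a hydrogen bond to the acetyl group on an acceptor-substituted ring.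

**Compound list**

1 | 2,4-dihydroxyacetophenone | CC(=O)c1ccc(O)cc1O | starting material
2 | 1-(2,4-dihydroxy-5-iodophenyl)ethanone | CC(=O)c1cc(I)c(O)cc1O | intermediate
3 | (E)-3-methylpent-2-en-4-yn-1-ol | C#C/C(C)=C/CO | starting material
4 | 1-[2,4-dihydroxy-5-[(3E)-5-hydroxy-3-methylpent-3-en-1-yn-1-yl]phenyl]ethanone (alkynylphenol, not isolated) | CC(=O)c1cc(C#C/C(C)=C/CO)c(O)cc1O | intermediate
5 | 1-[6-hydroxy-2-[(2E)-4-hydroxybut-2-en-2-yl]-1-benzofuran-5-yl]ethanone | CC(=O)c1cc2cc(/C(C)=C/CO)oc2cc1O | intermediate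
6 | (2E)-3-(5-acetyl-6-hydroxy-1-benzofuran-2-yl)but-2-enal | CC(=O)c1cc2cc(/C(C)=C/C=O)oc2cc1O | intermediate
7 | (2E)-3-[5-acetyl-6-(tert-butyldimethylsilyloxy)-1-benzofuran-2-yl]but-2-enal | CC(=O)c1cc2cc(/C(C)=C/C=O)oc2cc1O[Si](C)(C)C(C)(C)C | intermediate
8 | 1-[6-(tert-butyldimethylsilyloxy)-2-[(2E)-penta-2,4-dien-2-yl]-1-benzofuran-5-yl]ethanone | CC(=O)c1cc2cc(/C(C)=C/C=C)oc2cc1O[Si](C)(C)C(C)(C)C | intermediate
9 | 4-bromo-3-methoxyphenol | COc1cc(O)ccc1Br | starting material
10 | (4-bromo-3-methoxyphenoxy)(tert-butyl)dimethylsilane | COc1cc(O[Si](C)(C)C(C)(C)C)ccc1Br | intermediate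
11 | [4-(tert-butyldimethylsilyloxy)-2-methoxyphenyl]lithium (not isolated) | COc1cc(O[Si](C)(C)C(C)(C)C)ccc1[Li] | intermediate
12 | lithium [4-(tert-butyldimethylsilyloxy)-2-methoxyphenyl]triisopropoxyborate (not isolated) | COc1cc(O[Si](C)(C)C(C)(C)C)ccc1[B-](OC(C)C)(OC(C)C)OC(C)C.[Li+] | intermediate
13 | [4-(tert-butyldimethylsilyloxy)-2-methoxyphenyl]boronic acid | COc1cc(O[Si](C)(C)C(C)(C)C)ccc1B(O)O | intermediate
14 | 1-[6-(tert-butyldimethylsilyloxy)-2-[(2E,4S)-4-[4-(tert-butyldimethylsilyloxy)-2-methoxyphenyl]pent-2-en-2-yl]-1-benzofuran-5-yl]ethanone | COc1cc(O[Si](C)(C)C(C)(C)C)ccc1[C@@H](C)/C=C(\C)c1cc2cc(C(C)=O)c(O[Si](C)(C)C(C)(C)C)cc2o1 | intermediate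
15 | 1-[6-hydroxy-2-[(2E,4S)-4-(4-hydroxy-2-methoxyphenyl)pent-2-en-2-yl]-1-benzofuran-5-yl]ethanone | COc1cc(O)ccc1[C@@H](C)/C=C(\C)c1cc2cc(C(C)=O)c(O)cc2o1 | intermediate
16 | 3-methyl-2-butenal | CC(C)=CC=O | starting material
17 | 1-[6-hydroxy-2-[(2E,4S)-4-[6-methoxy-3-(3-methylbut-2-en-1-ylidene)-4-oxocyclohexa-1,5-dien-1-yl]pent-2-en-2-yl]-1-benzofuran-5-yl]ethanone (ortho-quinone methide, not isolated) | COC1=CC(=O)C(=CC=C(C)C)C=C1[C@@H](C)/C=C(\C)c1cc2cc(C(C)=O)c(O)cc2o1 | intermediate
18 | 1-[6-hydroxy-2-[(2E,4S)-4-(7-methoxy-2,2-dimethyl-2H-chromen-6-yl)pent-2-en-2-yl]-1-benzofuran-5-yl]ethanone | COc1cc2c(cc1[C@@H](C)/C=C(\C)c1cc3cc(C(C)=O)c(O)cc3o1)C=CC(C)(C)O2 | target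

**Step count**

Total: 10 steps. Longest linear sequence: 8 steps (steps 1, 2, 3, 4, 5, 8, 9, 10); steps 6 and 7 form the side branch.

**Steps most likely to fail**

Step 8. Facial selection at the allylnickel may be poor with the ortho-methoxy boronic acid and the allyl unit bearing a fully substituted terminus. Protodeboronation of the electron-rich boronic acid may outrun transmetalation, and π–σ–π isomerisation of the allyl may erode the E geometry. The fallback sets out from 10 and comes back at 15. Stille coupling of 10 with Bu3SnCH=CH2 (Pd(PPh3)4, toluene, 100 °C) should give tert-butyl(4-ethenyl-3-methoxyphenoxy)dimethylsilane F1. Rhodium-catalysed asymmetric hydroformylation of the styrene (Rh(acac)(CO)2, chiral bis(diazaphospholane) ligand of the appropriate antipode, CO/H2, toluene, 60 °C) should give the branched aldehyde (2R)-2-[4-(tert-butyldimethylsilyloxy)-2-methoxyphenyl]propanal F2. The aldehyde is used crude, to limit racemisation, in a Wittig reaction with Ph3P=C(CH3)CHO (toluene, 60–80 °C) to give (2E,4S)-4-[4-(tert-butyldimethylsilyloxy)-2-methoxyphenyl]-2-methylpent-2-enal F3. Colvin homologation of the enal (Me3SiCHN2, LiN(iPr)2, THF, −78 °C → rt) should give tert-butyl-[3-methoxy-4-[(2S,3E)-4-methylhex-3-en-5-yn-2-yl]phenoxy]dimethylsilane F4. Sonogashira coupling of this enyne with 2 under the conditions of step 2 should give the alkynylphenol 1-[5-[(3E,5S)-5-[4-(tert-butyldimethylsilyloxy)-2-methoxyphenyl]-3-methylhex-3-en-1-yn-1-yl]-2,4-dihydroxyphenyl]ethanone F5, which should cycloisomerise in the same flask to 1-[2-[(2E,4S)-4-[4-(tert-butyldimethylsilyloxy)-2-methoxyphenyl]pent-2-en-2-yl]-6-hydroxy-1-benzofuran-5-yl]ethanone F6. Bu4NF/AcOH (THF, 0 °C → rt) then removes the remaining silyl group and delivers 15.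

Step 10. Condensation may also occur at the carbon between OH and OMe or on the chelated benzofuran phenol, or the mono-hydroxylated ring may react so slowly that 16 self-condenses. The fallback sets out from 15 and comes back at 18. Selective O-alkylation of the non-chelated phenol with 3-chloro-3-methylbut-1-yne (CuCl2·2H2O cat., DBU, MeCN, 0 °C) should give 1-[6-hydroxy-2-[(2E,4S)-4-[2-methoxy-4-(2-methylbut-3-yn-2-yloxy)phenyl]pent-2-en-2-yl]-1-benzofuran-5-yl]ethanone F7. Heating this aryl propargyl ether (N,N-diethylaniline or xylene, 140–180 °C) should trigger an aromatic propargyl Claisen rearrangement to the allenylphenol 1-[6-hydroxy-2-[(2E,4S)-4-[4-hydroxy-2-methoxy-5-(3-methylbuta-1,2-dien-1-yl)phenyl]pent-2-en-2-yl]-1-benzofuran-5-yl]ethanone F8. A 1,5-hydrogen shift in the allenylphenol leads to the same ortho-quinone methide 17, and oxa-6π closure gives 18.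

Step 5. The ylide may also attack or enolise the aryl methyl ketone, the ortho silyl group may migrate to the enolate, or the diene may oligomerise on work-up. The fallback sets out from 3 and comes back at 8; it makes the diene before the ketone-bearing arene is attached. MnO2 oxidation of 3 (CH2Cl2, rt) should give (2E)-3-methylpent-2-en-4-ynal F9. Wittig methylenation of the ynal (Ph3P=CH2 from Ph3PCH3Br and KN(SiMe3)2, Et2O/THF, −78 → 0 °C) should give the volatile (3E)-4-methylhexa-1,3-dien-5-yne F10, kept in solution. Sonogashira coupling of the dienyne with 2 (PdCl2(PPh3)2, CuI, Et3N, DMF, 60 °C) should give the alkynylphenol 1-[2,4-dihydroxy-5-[(3E)-3-methylhexa-3,5-dien-1-yn-1-yl]phenyl]ethanone F11, which should cycloisomerise in the same flask to 1-[6-hydroxy-2-[(2E)-penta-2,4-dien-2-yl]-1-benzofuran-5-yl]ethanone F12. Silylation of this phenol (TBSCl, imidazole, DMF, rt) returns to 8.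

**Further compounds**

F1 | step 8 | tert-butyl(4-ethenyl-3-methoxyphenoxy)dimethylsilane | COc1cc(O[Si](C)(C)C(C)(C)C)ccc1C=C
F2 | step 8 | (2R)-2-[4-(tert-butyldimethylsilyloxy)-2-methoxyphenyl]propanal | COc1cc(O[Si](C)(C)C(C)(C)C)ccc1[C@@H](C)C=O
F3 | step 8 | (2E,4S)-4-[4-(tert-butyldimethylsilyloxy)-2-methoxyphenyl]-2-methylpent-2-enal | COc1cc(O[Si](C)(C)C(C)(C)C)ccc1[C@@H](C)/C=C(\C)C=O
F4 | step 8 | tert-butyl-[3-methoxy-4-[(2S,3E)-4-methylhex-3-en-5-yn-2-yl]phenoxy]dimethylsilane | COc1cc(O[Si](C)(C)C(C)(C)C)ccc1[C@@H](C)/C=C(\C)C#C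
F5 | step 8 | 1-[5-[(3E,5S)-5-[4-(tert-butyldimethylsilyloxy)-2-methoxyphenyl]-3-methylhex-3-en-1-yn-1-yl]-2,4-dihydroxyphenyl]ethanone | COc1cc(O[Si](C)(C)C(C)(C)C)ccc1[C@@H](C)/C=C(\C)C#Cc1cc(C(C)=O)c(O)cc1O
F6 | step 8 | 1-[2-[(2E,4S)-4-[4-(tert-butyldimethylsilyloxy)-2-methoxyphenyl]pent-2-en-2-yl]-6-hydroxy-1-benzofuran-5-yl]ethanone | COc1cc(O[Si](C)(C)C(C)(C)C)ccc1[C@@H](C)/C=C(\C)c1cc2cc(C(C)=O)c(O)cc2o1
F7 | step 10 | 1-[6-hydroxy-2-[(2E,4S)-4-[2-methoxy-4-(2-methylbut-3-yn-2-yloxy)phenyl]pent-2-en-2-yl]-1-benzofuran-5-yl]ethanone | COc1cc(OC(C)(C)C#C)ccc1[C@@H](C)/C=C(\C)c1cc2cc(C(C)=O)c(O)cc2o1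
F8 | step 10 | 1-[6-hydroxy-2-[(2E,4S)-4-[4-hydroxy-2-methoxy-5-(3-methylbuta-1,2-dien-1-yl)phenyl]pent-2-en-2-yl]-1-benzofuran-5-yl]ethanone | COc1cc(O)c(C=C=C(C)C)cc1[C@@H](C)/C=C(\C)c1cc2cc(C(C)=O)c(O)cc2o1
F9 | step 5 | (2E)-3-methylpent-2-en-4-ynal | C#C/C(C)=C/C=O
F10 | step 5 | (3E)-4-methylhexa-1,3-dien-5-yne | C#C/C(C)=C/C=C
F11 | step 5 | 1-[2,4-dihydroxy-5-[(3E)-3-methylhexa-3,5-dien-1-yn-1-yl]phenyl]ethanone | CC(=O)c1cc(C#C/C(C)=C/C=C)c(O)cc1O
F12 | step 5 | 1-[6-hydroxy-2-[(2E)-penta-2,4-dien-2-yl]-1-benzofuran-5-yl]ethanone | CC(=O)c1cc2cc(/C(C)=C/C=C)oc2cc1O
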